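**Retrosynthetic overview**

1. Endgame: the vicinal bromochloride is traced back to the homoprenyl olefin (asymmetric epoxidation, bromohydrin, 1,2-bromine shift with chloride capture), and the tertiary vinyl carbinol to an (E)-allylic alcohol made from a terminal alkyne (asymmetric epoxidation, reductive fragmentation). This leaves a 7-oxabicyclo[2.2.1]heptane carrying only a butynyl and a homoprenyl chain.
2. Key disconnection: the bonds C6–C1 and O7–C4 of the oxabicycle are cut together. This opens both rings to an acyclic methyl ketone (O7=C1) whose quaternary C3 carries a cyclopropane C4–C5–C6 with two ester groups on C6; the esters are removed after the key step by saponification and two decarboxylations.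
3. Enabling feature: O7 and the C5–C6 bridge both span the bridgeheads C1 and C4, so the ring O7–C1–C6–C5–C4 is the sum of a carbonyl group and a three-carbon unit, and the C2–C3 tether places the carbonyl oxygen in five-ring distance of the cyclopropane CH. Strain release drives the step; the oxolane O7–C1–C2–C3–C4 closes first, the cyclohexane C1–C6 (which is also the second oxolane) second.
4. The keto cyclopropane comes from geranyl hex-5-ynoate: an enantioselective Ireland–Claisen rearrangement forms C2–C3 with both stereocentres, methyllithium gives the methyl ketone, and an enantioselective cyclopropanation of the new vinyl group sets the cyclopropane CH.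
5. Starting materials: geraniol and hex-5-ynoic acid.

Key step: step 5

Assumption: the sense of induction of the two chiral reagents that act without substrate help (the bromoborane of step 2 and the bisoxazoline ligand of step 4) is taken as written for the bromoborane, and the ligand is to be the enantiomer that gives 10; if a trial shows the opposite sense, the antipodal reagent is used and nothing else changes.

Locants in the text (C1–C6, O7) are those of the oxabicycle in the target: C1 methyl-bearing bridgehead, C2 CH with the hydroxylated chain, C3 quaternary carbon, C4 bridgehead CH, C5–C6 the CH2–CH2 bridge. The systematic names of 11–14 renumber the ring because of the carboxyl groups (their C2 is C6 of the text).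

**Route**

Step 1
Reactants: 1 geraniol; 2 hex-5-ynoic acid
Product: 3 (2E)-3,7-dimethylocta-2,6-dien-1-yl hex-5-ynoate
Conditions: DCC, DMAP (cat.), CH2Cl2, 0 °C → rt
Reagents that add atoms: none
Why: Steglich esterification of a primary allylic alcohol is reliable, leaves the (E)-olefin and the alkyne untouched and forms no stereocentre.

Step 2
Reactants: 3 (2E)-3,7-dimethylocta-2,6-dien-1-yl hex-5-ynoate
Product: 6 (2S,3R)-2-(but-3-yn-1-yl)-3-ethenyl-3,7-dimethyloct-6-enoic acid, via boron ketene acetal 4 (not isolated), via boron carboxylate 5 (not isolated)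
Conditions: (4S,5S)-2-bromo-1,3-bis[3,5-bis(trifluoromethyl)phenylsulfonyl]-4,5-diphenyl-1,3,2-diazaborolidine (1.2 equiv), iPr2NEt, CH2Cl2, −78 °C; then −20 → 4 °C, several days; aq. work-up
Reagents that add atoms: none
Why: Soft enolisation should give the O-boron ketene acetal with the butynyl-bearing chain cis to O–B, and the chair [3,3] shift (enantioselective Ireland–Claisen rearrangement) with the homoprenyl group equatorial and the methyl group axial fixes the C2/C3 relationship, while the C2-symmetric boron ligand selects the enantiotopic face, so that C2 (S) and the quaternary C3 (R) are both set here.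

Step 3
Reactants: 6 (2S,3R)-2-(but-3-yn-1-yl)-3-ethenyl-3,7-dimethyloct-6-enoic acid
Product: 9 (3S,4R)-4-ethenyl-4,8-dimethyl-3-[4-(trimethylsilyl)but-3-yn-1-yl]non-7-en-2-one, via trilithio adduct 7 (not isolated), via bis-silyl ketal 8 (not isolated)
Conditions: MeLi (3.5 equiv), Et2O, 0 °C → rt; then Me3SiCl (excess), 0 °C → rt; then 1 M HCl
Reagents that add atoms: methyllithium, C[Li]; chlorotrimethylsilane, C[Si](C)(C)Cl
Why: Addition of methyllithium to the lithium carboxylate stops at the gem-diolate (acid to methyl ketone conversion), the chlorosilane quench destroys excess reagent before the ketone is released and silylates the lithium acetylide at carbon, and the α-stereocentre should survive because the tetrahedral adduct cannot enolise.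

Step 4
Reactants: 9 (3S,4R)-4-ethenyl-4,8-dimethyl-3-[4-(trimethylsilyl)but-3-yn-1-yl]non-7-en-2-one
Product: 10 dimethyl (2S)-2-{(3S,4R)-4,8-dimethyl-2-oxo-3-[4-(trimethylsilyl)but-3-yn-1-yl]non-7-en-4-yl}cyclopropane-1,1-dicarboxylate
Conditions: [Cu(MeCN)4]PF6 (10 mol%), chiral side-armed bisoxazoline ligand (12 mol%, the enantiomer that gives 10), PhI=C(CO2Me)2 (1.3 equiv), 4 Å MS, PhMe, −20 °C → rt
Reagents that add atoms: phenyliodonium bis(methoxycarbonyl)methanide, COC(=O)[C-](C(=O)OC)[I+]c1ccccc1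
Why: Copper-catalysed asymmetric cyclopropanation with a malonate carbenoid should occur at the only monosubstituted olefin (the trisubstituted olefin and the silyl alkyne are more hindered toward the bulky carbenoid), and the C2-symmetric ligand rather than the neighbouring quaternary centre selects the alkene face, so that the new ring CH is (S).

Step 5
Reactants: 10 dimethyl (2S)-2-{(3S,4R)-4,8-dimethyl-2-oxo-3-[4-(trimethylsilyl)but-3-yn-1-yl]non-7-en-4-yl}cyclopropane-1,1-dicarboxylate
Product: 11 dimethyl (1R,4R,5S,6S)-1,5-dimethyl-5-(4-methylpent-3-en-1-yl)-6-[4-(trimethylsilyl)but-3-yn-1-yl]-7-oxabicyclo[2.2.1]heptane-2,2-dicarboxylate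
Conditions: Sc(OTf)3 (20 mol%), 4 Å MS, ClCH2CH2Cl, rt → 50 °C
Reagents that add atoms: none
Why: Sc(OTf)3 chelates the gem-diester and polarises the cyclopropane bond between the ring CH and the malonate carbon; the ketone oxygen attacks that CH from the rear (5-exo-tet, helped by the quaternary neighbour) to give a cyclic oxocarbenium/scandium malonate zwitterion, whose malonate carbon then adds to the oxocarbenium carbon (6-exo-trig for the carbocycle, which at the same time completes the second oxolane). The closest known reaction type is the Lewis-acid-catalysed intramolecular formal [3+2] cross-cycloaddition of cyclopropane-1,1-diesters with tethered ketones to oxa-bridged bicycles. The bridgehead CH (C4) is set by inversion of the (S)-cyclopropane centre, which places the C5–C6 bridge syn to the C3 methyl group and anti to the homoprenyl chain; the methyl-bearing bridgehead (C1) is set by the bridge itself, because the tethered malonate can reach only one face of the planar oxocarbenium ion. The step needs stereospecific oxygen attack rather than a halide relay or capture of the activated ring by the trisubstituted olefin or the silyl alkyne; the non-nucleophilic triflate counter-ion, the five-membered transition state through the carbonyl oxygen and the mild conditions should secure this. Release of the cyclopropane strain pays for the hindered C–C bond that is formed beside the C2 side chain.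

Step 6
Reactants: 11 dimethyl (1R,4R,5S,6S)-1,5-dimethyl-5-(4-methylpent-3-en-1-yl)-6-[4-(trimethylsilyl)but-3-yn-1-yl]-7-oxabicyclo[2.2.1]heptane-2,2-dicarboxylate
Product: 13 (1R,2RS,4R,5S,6S)-6-(but-3-yn-1-yl)-1,5-dimethyl-5-(4-methylpent-3-en-1-yl)-7-oxabicyclo[2.2.1]heptane-2-carboxylic acid, via malonic acid 12 (not isolated)
Conditions: KOH (excess), MeOH/H2O, 70 °C; then 1 M HCl, 0 °C; then PhMe, 110 °C
Reagents that add atoms: potassium hydroxide, [K+].[OH-]
Why: Saponification of the non-enolisable gem-diester (which also cleaves the alkynyl–silicon bond) and thermal decarboxylation of the malonic acid under neutral conditions remove the first activating group without forming a β-alkoxy ester enolate that could open the oxygen bridge; the new centre at the carboxyl-bearing carbon is formed without control and is deleted in step 7.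

Step 7
Reactants: 13 (1R,2RS,4R,5S,6S)-6-(but-3-yn-1-yl)-1,5-dimethyl-5-(4-methylpent-3-en-1-yl)-7-oxabicyclo[2.2.1]heptane-2-carboxylic acid
Product: 15 (1S,2S,3S,4R)-2-(but-3-yn-1-yl)-1,3-dimethyl-3-(4-methylpent-3-en-1-yl)-7-oxabicyclo[2.2.1]heptane, via Barton ester 14 (not isolated)
Conditions: N-hydroxypyridine-2-thione, DCC, DMAP (cat.), CH2Cl2, rt, dark; then t-BuSH (excess), hν (tungsten lamp), rt
Reagents that add atoms: none
Why: Barton reductive decarboxylation replaces the remaining carboxyl group by hydrogen through a secondary radical that the thiol should quench faster than it can cyclise onto the side-chain alkyne, and no stereocentre of the core is touched.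

Step 8
Reactants: 15 (1S,2S,3S,4R)-2-(but-3-yn-1-yl)-1,3-dimethyl-3-(4-methylpent-3-en-1-yl)-7-oxabicyclo[2.2.1]heptane
Product: 17 (1S,2S,3S,4R)-2-[(3E)-5-hydroxy-3-methylpent-3-en-1-yl]-1,3-dimethyl-3-(4-methylpent-3-en-1-yl)-7-oxabicyclo[2.2.1]heptane, via alkenylalane 16 (not isolated)
Conditions: AlMe3 (3 equiv), Cp2ZrCl2 (0.3 equiv), CH2Cl2, 0 °C → rt; then n-BuLi, THF, −78 °C; (CH2O)n, → rt
Reagents that add atoms: trimethylaluminium, C[Al](C)C; formaldehyde (as paraformaldehyde), C=O
Why: Zirconium-catalysed syn-carboalumination of the terminal alkyne (Negishi carboalumination) puts the methyl group on the internal carbon and aluminium on the terminus, and hydroxymethylation of the derived alanate gives the (E)-trisubstituted allylic alcohol with retention of olefin geometry.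

Step 9
Reactants: 17 (1S,2S,3S,4R)-2-[(3E)-5-hydroxy-3-methylpent-3-en-1-yl]-1,3-dimethyl-3-(4-methylpent-3-en-1-yl)-7-oxabicyclo[2.2.1]heptane
Product: 18 (1S,2S,3S,4R)-2-{2-[(2S,3S)-3-(hydroxymethyl)-2-methyloxiran-2-yl]ethyl}-1,3-dimethyl-3-(4-methylpent-3-en-1-yl)-7-oxabicyclo[2.2.1]heptane
Conditions: Ti(OiPr)4 (10 mol%), L-(+)-diethyl tartrate (12 mol%), t-BuOOH, 4 Å MS, CH2Cl2, −20 °C
Reagents that add atoms: tert-butyl hydroperoxide, CC(C)(C)OO
Why: Sharpless asymmetric epoxidation acts only on the allylic alcohol (the homoprenyl olefin is not addressed), and the L-(+)-tartrate delivers oxygen to the face that gives the (2S,3S)-epoxy alcohol, which fixes the future carbinol centre as (S).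

Step 10
Reactants: 18 (1S,2S,3S,4R)-2-{2-[(2S,3S)-3-(hydroxymethyl)-2-methyloxiran-2-yl]ethyl}-1,3-dimethyl-3-(4-methylpent-3-en-1-yl)-7-oxabicyclo[2.2.1]heptane
Product: 19 (1S,2S,3S,4R)-2-{2-[(2S,3R)-3-(iodomethyl)-2-methyloxiran-2-yl]ethyl}-1,3-dimethyl-3-(4-methylpent-3-en-1-yl)-7-oxabicyclo[2.2.1]heptane
Conditions: I2, PPh3, imidazole, CH2Cl2, 0 °C
Reagents that add atoms: iodine, II
Why: Appel-type iodination of the primary alcohol leaves the epoxide intact and changes no stereocentre (the descriptor of the oxirane CH changes by priority only).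

Step 11
Reactants: 19 (1S,2S,3S,4R)-2-{2-[(2S,3R)-3-(iodomethyl)-2-methyloxiran-2-yl]ethyl}-1,3-dimethyl-3-(4-methylpent-3-en-1-yl)-7-oxabicyclo[2.2.1]heptane
Product: 21 (1S,2S,3S,4R)-1,3-dimethyl-3-(4-methylpent-3-en-1-yl)-2-{(3S)-3-methyl-3-[(triethylsilyl)oxy]pent-4-en-1-yl}-7-oxabicyclo[2.2.1]heptane, via lithium alkoxide 20 (not isolated)
Conditions: n-BuLi (1.1 equiv), THF, −78 °C; then Et3SiOTf (1.3 equiv), −78 → 0 °C
Reagents that add atoms: triethylsilyl trifluoromethanesulfonate, CC[Si](CC)(CC)OS(=O)(=O)C(F)(F)F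
Why: Iodine–lithium exchange triggers β-elimination with opening of the epoxide (reductive fragmentation of a 2,3-epoxy iodide) to the tertiary vinyl carbinolate, whose C–O bond is not broken so that the (S) centre from step 9 is kept, and the silyl triflate protects it for the halogenation steps.

Step 12
Reactants: 21 (1S,2S,3S,4R)-1,3-dimethyl-3-(4-methylpent-3-en-1-yl)-2-{(3S)-3-methyl-3-[(triethylsilyl)oxy]pent-4-en-1-yl}-7-oxabicyclo[2.2.1]heptane
Product: 22 (1S,2S,3S,4R)-3-{2-[(2R)-3,3-dimethyloxiran-2-yl]ethyl}-1,3-dimethyl-2-{(3S)-3-methyl-3-[(triethylsilyl)oxy]pent-4-en-1-yl}-7-oxabicyclo[2.2.1]heptane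
Conditions: D-fructose-derived ketone catalyst (1,2:4,5-di-O-isopropylidene-β-D-erythro-hexo-2,3-diulo-2,6-pyranose, 30 mol%), Oxone (2KHSO5·KHSO4·K2SO4), K2CO3, Bu4NHSO4 (cat.), MeCN/CH2(OMe)2, aq. Na2B4O7/Na2EDTA buffer, 0 °C
Reagents that add atoms: Oxone (active component potassium peroxymonosulfate), [K+].[O-]S(=O)(=O)OO
Why: Shi epoxidation with the D-fructose-derived dioxirane is selective for the electron-rich trisubstituted olefin over the hindered vinyl group and should give the (R)-epoxide by reagent control through the spiro transition state.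

Step 13
Reactants: 22 (1S,2S,3S,4R)-3-{2-[(2R)-3,3-dimethyloxiran-2-yl]ethyl}-1,3-dimethyl-2-{(3S)-3-methyl-3-[(triethylsilyl)oxy]pent-4-en-1-yl}-7-oxabicyclo[2.2.1]heptane
Product: 23 (1S,2S,3S,4R)-3-[(3R)-4-bromo-3-hydroxy-4-methylpentyl]-1,3-dimethyl-2-{(3S)-3-methyl-3-[(triethylsilyl)oxy]pent-4-en-1-yl}-7-oxabicyclo[2.2.1]heptane
Conditions: MgBr2·OEt2 (2 equiv), Et2O, −40 → −10 °C; cold aq. NaHCO3
Reagents that add atoms: magnesium bromide (etherate), Br[Mg]Br
Why: Lewis-acid-assisted opening of the trisubstituted epoxide by bromide at the tertiary carbon (halohydrin formation) leaves the secondary C–O bond intact, so the (R) carbinol centre is retained.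

Step 14
Reactants: 23 (1S,2S,3S,4R)-3-[(3R)-4-bromo-3-hydroxy-4-methylpentyl]-1,3-dimethyl-2-{(3S)-3-methyl-3-[(triethylsilyl)oxy]pent-4-en-1-yl}-7-oxabicyclo[2.2.1]heptane
Product: 25 (1S,2S,3S,4R)-3-[(3S)-3-bromo-4-chloro-4-methylpentyl]-1,3-dimethyl-2-{(3S)-3-methyl-3-[(triethylsilyl)oxy]pent-4-en-1-yl}-7-oxabicyclo[2.2.1]heptane, via secondary triflate 24 (not isolated)
Conditions: Tf2O (1.2 equiv), 2,6-lutidine, CH2Cl2, −78 °C; then Bu4NCl (3 equiv), −78 → −20 °C
Reagents that add atoms: tetrabutylammonium chloride, CCCC[N+](CCCC)(CCCC)CCCC.[Cl-]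
Why: The antiperiplanar tertiary bromine displaces the triflate with inversion (neighbouring-group participation) to a bromonium ion that chloride opens at the tertiary carbon, which amounts to a stereospecific 1,2-bromine shift with deoxychlorination and should give the (S)-bromide beside the tertiary chloride.

Step 15
Reactants: 25 (1S,2S,3S,4R)-3-[(3S)-3-bromo-4-chloro-4-methylpentyl]-1,3-dimethyl-2-{(3S)-3-methyl-3-[(triethylsilyl)oxy]pent-4-en-1-yl}-7-oxabicyclo[2.2.1]heptane
Product: 26 (3S)-5-[(1S,2S,3S,4R)-3-[(3S)-3-bromo-4-chloro-4-methylpentyl]-1,3-dimethyl-7-oxabicyclo[2.2.1]heptan-2-yl]-3-methylpent-1-en-3-ol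
Conditions: HF·pyridine, pyridine, THF, 0 °C → rt
Reagents that add atoms: none
Why: Buffered fluoride cleavage of the triethylsilyl ether frees the tertiary allylic alcohol without base-induced elimination of the vicinal bromochloride, and no stereocentre is affected.

**Compound list**

1 | geraniol, (2E)-3,7-dimethylocta-2,6-dien-1-ol | CC(C)=CCC/C(C)=C/CO | starting material
2 | hex-5-ynoic acid | C#CCCCC(=O)O | starting material
3 | (2E)-3,7-dimethylocta-2,6-dien-1-yl hex-5-ynoate | C#CCCCC(=O)OC/C=C(C)/CCC=C(C)C | intermediate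
4 | O-boron ketene acetal of 3: butynyl-bearing chain cis to O–B, boron held in the (4S,5S)-1,3-bis[3,5-bis(trifluoromethyl)phenylsulfonyl]-4,5-diphenyl-1,3,2-diazaborolidine | C#CCC/C=C(/OC/C=C(C)/CCC=C(C)C)\OB1N(S(=O)(=O)c2cc(cc(c2)C(F)(F)F)C(F)(F)F)[C@@H](c2ccccc2)[C@H](c2ccccc2)N1S(=O)(=O)c1cc(cc(c1)C(F)(F)F)C(F)(F)F | intermediate
5 | boron carboxylate of acid 6 (same diazaborolidinyl group on the carboxyl oxygen) | C#CCC[C@H](C(=O)OB1N(S(=O)(=O)c2cc(cc(c2)C(F)(F)F)C(F)(F)F)[C@@H](c2ccccc2)[C@H](c2ccccc2)N1S(=O)(=O)c1cc(cc(c1)C(F)(F)F)C(F)(F)F)[C@](C)(CCC=C(C)C)C=C | intermediate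
6 | (2S,3R)-2-(but-3-yn-1-yl)-3-ethenyl-3,7-dimethyloct-6-enoic acid | C#CCC[C@H](C(=O)O)[C@](C)(CCC=C(C)C)C=C | intermediate
7 | trilithio adduct: lithium acetylide and dilithium 1,1-diolate formed from 6 and MeLi | [Li]C#CCC[C@H](C(C)(O[Li])O[Li])[C@](C)(CCC=C(C)C)C=C | intermediate
8 | bis(trimethylsilyl) ketal of 9, C-silylated alkyne | C[Si](C)(C)C#CCC[C@H](C(C)(O[Si](C)(C)C)O[Si](C)(C)C)[C@](C)(CCC=C(C)C)C=C | intermediate
9 | (3S,4R)-4-ethenyl-4,8-dimethyl-3-[4-(trimethylsilyl)but-3-yn-1-yl]non-7-en-2-one | C[Si](C)(C)C#CCC[C@H](C(C)=O)[C@](C)(CCC=C(C)C)C=C | intermediate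
10 | dimethyl (2S)-2-{(3S,4R)-4,8-dimethyl-2-oxo-3-[4-(trimethylsilyl)but-3-yn-1-yl]non-7-en-4-yl}cyclopropane-1,1-dicarboxylate | C[Si](C)(C)C#CCC[C@H](C(C)=O)[C@](C)(CCC=C(C)C)[C@@H]1CC1(C(=O)OC)C(=O)OC | intermediate
11 | dimethyl (1R,4R,5S,6S)-1,5-dimethyl-5-(4-methylpent-3-en-1-yl)-6-[4-(trimethylsilyl)but-3-yn-1-yl]-7-oxabicyclo[2.2.1]heptane-2,2-dicarboxylate | C[Si](C)(C)C#CCC[C@H]1[C@](C)(CCC=C(C)C)[C@H]2CC(C(=O)OC)(C(=O)OC)[C@]1(C)O2 | intermediate
12 | (1R,4R,5S,6S)-6-(but-3-yn-1-yl)-1,5-dimethyl-5-(4-methylpent-3-en-1-yl)-7-oxabicyclo[2.2.1]heptane-2,2-dicarboxylic acid | C#CCC[C@H]1[C@](C)(CCC=C(C)C)[C@H]2CC(C(=O)O)(C(=O)O)[C@]1(C)O2 | intermediate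
13 | (1R,2RS,4R,5S,6S)-6-(but-3-yn-1-yl)-1,5-dimethyl-5-(4-methylpent-3-en-1-yl)-7-oxabicyclo[2.2.1]heptane-2-carboxylic acid (both epimers at the carboxyl-bearing carbon, which is left undefined in the SMILES) | C#CCC[C@H]1[C@](C)(CCC=C(C)C)[C@H]2CC(C(=O)O)[C@]1(C)O2 | intermediate
14 | 2-thioxopyridin-1(2H)-yl ester of 13 (Barton ester) | C#CCC[C@H]1[C@](C)(CCC=C(C)C)[C@H]2CC(C(=O)ON3C=CC=CC3=S)[C@]1(C)O2 | intermediate
15 | (1S,2S,3S,4R)-2-(but-3-yn-1-yl)-1,3-dimethyl-3-(4-methylpent-3-en-1-yl)-7-oxabicyclo[2.2.1]heptane | C#CCC[C@H]1[C@](C)(CCC=C(C)C)[C@H]2CC[C@]1(C)O2 | intermediate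
16 | (1S,2S,3S,4R)-2-[(3E)-4-(dimethylalumanyl)-3-methylbut-3-en-1-yl]-1,3-dimethyl-3-(4-methylpent-3-en-1-yl)-7-oxabicyclo[2.2.1]heptane | C[Al](C)/C=C(C)/CC[C@H]1[C@](C)(CCC=C(C)C)[C@H]2CC[C@]1(C)O2 | intermediate
17 | (1S,2S,3S,4R)-2-[(3E)-5-hydroxy-3-methylpent-3-en-1-yl]-1,3-dimethyl-3-(4-methylpent-3-en-1-yl)-7-oxabicyclo[2.2.1]heptane | OC/C=C(C)/CC[C@H]1[C@](C)(CCC=C(C)C)[C@H]2CC[C@]1(C)O2 | intermediate
18 | (1S,2S,3S,4R)-2-{2-[(2S,3S)-3-(hydroxymethyl)-2-methyloxiran-2-yl]ethyl}-1,3-dimethyl-3-(4-methylpent-3-en-1-yl)-7-oxabicyclo[2.2.1]heptane | OC[C@@H]3O[C@@]3(C)CC[C@H]1[C@](C)(CCC=C(C)C)[C@H]2CC[C@]1(C)O2 | intermediate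
19 | (1S,2S,3S,4R)-2-{2-[(2S,3R)-3-(iodomethyl)-2-methyloxiran-2-yl]ethyl}-1,3-dimethyl-3-(4-methylpent-3-en-1-yl)-7-oxabicyclo[2.2.1]heptane | IC[C@@H]3O[C@@]3(C)CC[C@H]1[C@](C)(CCC=C(C)C)[C@H]2CC[C@]1(C)O2 | intermediate
20 | lithium (3S)-5-[(1S,2S,3S,4R)-1,3-dimethyl-3-(4-methylpent-3-en-1-yl)-7-oxabicyclo[2.2.1]heptan-2-yl]-3-methylpent-1-en-3-olate | C=C[C@@](C)(O[Li])CC[C@H]1[C@](C)(CCC=C(C)C)[C@H]2CC[C@]1(C)O2 | intermediate
21 | (1S,2S,3S,4R)-1,3-dimethyl-3-(4-methylpent-3-en-1-yl)-2-{(3S)-3-methyl-3-[(triethylsilyl)oxy]pent-4-en-1-yl}-7-oxabicyclo[2.2.1]heptane | C=C[C@@](C)(O[Si](CC)(CC)CC)CC[C@H]1[C@](C)(CCC=C(C)C)[C@H]2CC[C@]1(C)O2 | intermediate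
22 | (1S,2S,3S,4R)-3-{2-[(2R)-3,3-dimethyloxiran-2-yl]ethyl}-1,3-dimethyl-2-{(3S)-3-methyl-3-[(triethylsilyl)oxy]pent-4-en-1-yl}-7-oxabicyclo[2.2.1]heptane | C=C[C@@](C)(O[Si](CC)(CC)CC)CC[C@H]1[C@](C)(CC[C@H]3OC3(C)C)[C@H]2CC[C@]1(C)O2 | intermediate
23 | (1S,2S,3S,4R)-3-[(3R)-4-bromo-3-hydroxy-4-methylpentyl]-1,3-dimethyl-2-{(3S)-3-methyl-3-[(triethylsilyl)oxy]pent-4-en-1-yl}-7-oxabicyclo[2.2.1]heptane | C=C[C@@](C)(O[Si](CC)(CC)CC)CC[C@H]1[C@](C)(CC[C@@H](O)C(C)(C)Br)[C@H]2CC[C@]1(C)O2 | intermediate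
24 | trifluoromethanesulfonate of 23 at the secondary (3R) hydroxyl | C=C[C@@](C)(O[Si](CC)(CC)CC)CC[C@H]1[C@](C)(CC[C@@H](OS(=O)(=O)C(F)(F)F)C(C)(C)Br)[C@H]2CC[C@]1(C)O2 | intermediate
25 | (1S,2S,3S,4R)-3-[(3S)-3-bromo-4-chloro-4-methylpentyl]-1,3-dimethyl-2-{(3S)-3-methyl-3-[(triethylsilyl)oxy]pent-4-en-1-yl}-7-oxabicyclo[2.2.1]heptane | C=C[C@@](C)(O[Si](CC)(CC)CC)CC[C@H]1[C@](C)(CC[C@H](Br)C(C)(C)Cl)[C@H]2CC[C@]1(C)O2 | intermediate
26 | (3S)-5-[(1S,2S,3S,4R)-3-[(3S)-3-bromo-4-chloro-4-methylpentyl]-1,3-dimethyl-7-oxabicyclo[2.2.1]heptan-2-yl]-3-methylpent-1-en-3-ol | C=C[C@@](C)(O)CC[C@H]1[C@](C)(CC[C@H](Br)C(C)(C)Cl)[C@H]2CC[C@]1(C)O2 | target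

**Step count and risks**

Total step count: 15. Longest linear sequence: 15 steps (from geraniol 1; the route is fully linear).

Steps most likely to fail:

1. Step 5 (key step). The attack of the ketone oxygen on the hindered cyclopropane CH may be slow. Then capture of the activated ring by the trisubstituted olefin, epimerisation beside the ketone, or stalling of the last C–C closure next to the C2 chain may take over. Fallback, from 9 back to 11, reverses the bond order by a halide relay on the C4 epimer. Cyclopropanation of 9 as in step 4 but with the antipodal ligand should give dimethyl (2R)-2-{(3S,4R)-4,8-dimethyl-2-oxo-3-[4-(trimethylsilyl)but-3-yn-1-yl]non-7-en-4-yl}cyclopropane-1,1-dicarboxylate F1. MgI2 in THF at 60 °C should open it by iodide attack with inversion to the magnesium enolate of dimethyl 2-[(2S,3S,4S)-4-acetyl-2-iodo-3-methyl-3-(4-methylpent-3-en-1-yl)-8-(trimethylsilyl)oct-7-yn-1-yl]propanedioate F2. Aldol addition of this enolate to the ketone and displacement of iodide by the new alkoxide (second inversion) should arrive at 11 with the same configuration.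

2. Step 4. Carbenoid transfer may compete at the trisubstituted olefin or the silyl alkyne, and facial control at the hindered vinyl group may be incomplete. Fallback, from 9 back to 10, masks the competing olefin. Br2 (1 equiv, CH2Cl2, −78 °C) should add selectively to the trisubstituted olefin to give (3S,4R,7RS)-7,8-dibromo-4-ethenyl-4,8-dimethyl-3-[4-(trimethylsilyl)but-3-yn-1-yl]nonan-2-one F3. The cyclopropanation is then run on F3 to give dimethyl (2S)-2-{(3S,4R,7RS)-7,8-dibromo-4,8-dimethyl-2-oxo-3-[4-(trimethylsilyl)but-3-yn-1-yl]nonan-4-yl}cyclopropane-1,1-dicarboxylate F4, from which any epimer at the ring CH is removed by chromatography. Zinc dust in AcOH/Et2O then returns the olefin and gives 10.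

3. Step 14. The bromonium ion may lose a proton to give an allylic bromide, may be captured by the bridging ether oxygen, or the bromine shift may be incomplete so that the regioisomeric chloride forms. Fallback, from 22 back to 25, avoids the shift. Li2NiBr4 in THF should open epoxide 22 at the secondary carbon with inversion to (1S,2S,3S,4R)-3-[(3S)-3-bromo-4-hydroxy-4-methylpentyl]-1,3-dimethyl-2-{(3S)-3-methyl-3-[(triethylsilyl)oxy]pent-4-en-1-yl}-7-oxabicyclo[2.2.1]heptane F5. SOCl2 with 2,6-lutidine in CH2Cl2 at −20 °C then converts the tertiary alcohol into the chloride with retention at the bromide-bearing carbon (neighbouring bromine), which gives 25.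

Further compounds
F1 | step 5 | dimethyl (2R)-2-{(3S,4R)-4,8-dimethyl-2-oxo-3-[4-(trimethylsilyl)but-3-yn-1-yl]non-7-en-4-yl}cyclopropane-1,1-dicarboxylate | C[Si](C)(C)C#CCC[C@H](C(C)=O)[C@](C)(CCC=C(C)C)[C@H]1CC1(C(=O)OC)C(=O)OC
F2 | step 5 | dimethyl 2-[(2S,3S,4S)-4-acetyl-2-iodo-3-methyl-3-(4-methylpent-3-en-1-yl)-8-(trimethylsilyl)oct-7-yn-1-yl]propanedioate | C[Si](C)(C)C#CCC[C@H](C(C)=O)[C@](C)(CCC=C(C)C)[C@@H](I)CC(C(=O)OC)C(=O)OC
F3 | step 4 | (3S,4R,7RS)-7,8-dibromo-4-ethenyl-4,8-dimethyl-3-[4-(trimethylsilyl)but-3-yn-1-yl]nonan-2-one | C[Si](C)(C)C#CCC[C@H](C(C)=O)[C@](C)(CCC(Br)C(C)(C)Br)C=C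
F4 | step 4 | dimethyl (2S)-2-{(3S,4R,7RS)-7,8-dibromo-4,8-dimethyl-2-oxo-3-[4-(trimethylsilyl)but-3-yn-1-yl]nonan-4-yl}cyclopropane-1,1-dicarboxylate | C[Si](C)(C)C#CCC[C@H](C(C)=O)[C@](C)(CCC(Br)C(C)(C)Br)[C@@H]1CC1(C(=O)OC)C(=O)OC
F5 | step 14 | (1S,2S,3S,4R)-3-[(3S)-3-bromo-4-hydroxy-4-methylpentyl]-1,3-dimethyl-2-{(3S)-3-methyl-3-[(triethylsilyl)oxy]pent-4-en-1-yl}-7-oxabicyclo[2.2.1]heptane | C=C[C@@](C)(O[Si](CC)(CC)CC)CC[C@H]1[C@](C)(CC[C@H](Br)C(C)(C)O)[C@H]2CC[C@]1(C)O2
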